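**Plan**
- Cuts: after removal of six O-benzyl groups, the two bonds of the dihydrofuran ring that hold the halves together are cut at once. These are C(spiro)–C8 of kaempferol ring A and C(hemiketal)–O7. The target is kaempferol plus its isomer 2-(4-hydroxybenzoyl)-4,6-dihydroxybenzofuran-3(2H)-one, minus H2.
- Enabling feature: the spiro carbon is the α-carbon of a 1,3-diketone (benzofuranone C3=O and the 4-hydroxybenzoyl C=O, which is masked as the hemiketal carbon). It sits on C8, ortho to O7, so the ring O7–C(OH)Ar–C(spiro)–C8–C7 is the adduct of a phenol C,O-bis-nucleophile with a diketone oxidised by two electrons.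
- Further cuts: C2–C3 (Dieckmann) and O1–C2 (Williamson) in the diketone half. The chromone half is kaempferol itself, on which protecting groups are moved until only the 7-OH is free.
- Forward ring order: rings A, B and C of the chromone come with kaempferol, the benzofuranone ring closes in step 8, the spiro dihydrofuran ring closes last in step 9, and hydrogenolysis ends the route.
- Stereochemistry: the spiro carbon (S) comes from a chiral trivalent iron phosphate catalyst in step 9. The hemiketal carbon (R) follows by thermodynamic relay (OH syn to C3=O, aryl syn to O1).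

Key step: step 9

Assumption: the binaphthyl phosphate enantiomer is taken to be the one exposing the face of bound 12 that leads to the (S)-spiro carbon; the sense of induction cannot be derived with certainty.

Step 1
Reactants: 1 kaempferol
Product: 2 kaempferol 3,5,7,4'-tetraacetate
Conditions: Ac2O, pyridine, 4-(dimethylamino)pyridine (cat.), rt → 60 °C
Reagents that add atoms: acetic anhydride, CC(=O)OC(C)=O
Why: Exhaustive O-acylation of phenols under nucleophilic catalysis takes all four hydroxyl groups, the chelated 5-OH included, and no stereocentre is involved.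

Step 2
Reactants: 2 kaempferol 3,5,7,4'-tetraacetate
Product: 3 3,5,4'-tri-O-acetylkaempferol (free 7-OH)
Conditions: PhSH (1.2 equiv), imidazole (0.4 equiv), N-methyl-2-pyrrolidone, 0 °C → rt
Reagents that add atoms: none
Why: Chemoselective thiolysis (transacylation) of an aryl ester: the 7-acetate belongs to the most acidic phenol of the flavonol, para to the carbon that carries the C4 carbonyl, so it is the best leaving group and is the one removed from peracylated flavones and flavonols under these conditions.

Step 3
Reactants: 3 3,5,4'-tri-O-acetylkaempferol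
Product: 4 3,5,4'-tri-O-acetyl-7-O-(methoxymethyl)kaempferol
Conditions: MOMCl, i-Pr2NEt, CH2Cl2, 0 °C → rt
Reagents that add atoms: chloromethyl methyl ether (MOMCl), COCCl
Why: O-Alkylation of the acidic 7-OH with a chloromethyl ether and a hindered amine base (acetal protection) is fast at low temperature and leaves the three aryl acetates in place.

Step 4
Reactants: 4 3,5,4'-tri-O-acetyl-7-O-(methoxymethyl)kaempferol
Product: 6 3,5,4'-tri-O-benzyl-7-O-(methoxymethyl)kaempferol, via 7-O-methoxymethylkaempferol 5 (not isolated)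
Conditions: K2CO3, MeOH/THF, rt, Ar; evaporate; BnBr (6 equiv), K2CO3, DMF, 70 °C
Reagents that add atoms: benzyl bromide, BrCc1ccccc1
Why: Carbonate-mediated transesterification followed in the same flask by Williamson etherification exchanges three esters for three benzyl ethers, warm DMF and excess halide being the usual way to alkylate the hydrogen-bonded 5-OH, while the MOM acetal is inert to base.

Step 5
Reactants: 6 3,5,4'-tri-O-benzyl-7-O-(methoxymethyl)kaempferol
Product: 7 3,5,4'-tri-O-benzylkaempferol (3,5-bis(benzyloxy)-2-[4-(benzyloxy)phenyl]-7-hydroxy-4H-chromen-4-one)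
Conditions: 3 M aq HCl, THF, 50 °C
Reagents that add atoms: none
Why: Acid-catalysed hydrolysis of the aryl MOM acetal is quick because the 7-phenol is a good leaving group, and dilute acid at this temperature should not touch the benzyl ethers.

Step 6
Reactants: 8 methyl 2,4,6-trihydroxybenzoate
Product: 9 methyl 2,4-bis(benzyloxy)-6-hydroxybenzoate
Conditions: BnBr (2.1 equiv), K2CO3, acetone, reflux
Reagents that add atoms: benzyl bromide, BrCc1ccccc1
Why: Williamson etherification stops after two alkylations because the last ortho hydroxyl group is locked in a hydrogen bond to the ester carbonyl.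

Step 7
Reactants: 9 methyl 2,4-bis(benzyloxy)-6-hydroxybenzoate; 10 2-bromo-1-[4-(benzyloxy)phenyl]ethan-1-one
Product: 11 methyl 2,4-bis(benzyloxy)-6-{2-[4-(benzyloxy)phenyl]-2-oxoethoxy}benzoate
Conditions: K2CO3, DMF, rt → 50 °C
Reagents that add atoms: none
Why: Williamson etherification with a very reactive α-bromo ketone in a dipolar aprotic solvent overcomes the chelation of the remaining phenol.

Step 8
Reactants: 11 methyl 2,4-bis(benzyloxy)-6-{2-[4-(benzyloxy)phenyl]-2-oxoethoxy}benzoate
Product: 12 [4,6-bis(benzyloxy)-3-hydroxy-1-benzofuran-2-yl][4-(benzyloxy)phenyl]methanone (enol tautomer of the 2-aroylbenzofuran-3(2H)-one)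
Conditions: t-BuOK, THF, 0 °C → rt; then 1 M HCl
Reagents that add atoms: none
Why: Dieckmann-type intramolecular Claisen condensation, a 5-exo-trig attack of the phenacyl ether enolate on the adjacent ester that is driven by formation of the stabilised diketonate, is the standard entry to 2-aroyl-3-hydroxybenzofurans from salicylate esters.

Step 9
Reactants: 7 3,5,4'-tri-O-benzylkaempferol; 12 [4,6-bis(benzyloxy)-3-hydroxy-1-benzofuran-2-yl][4-(benzyloxy)phenyl]methanone
Product: 14 (2S,8'R)-3',4,5',6-tetrakis(benzyloxy)-2',8'-bis[4-(benzyloxy)phenyl]-8'-hydroxy-8'H-spiro[1-benzofuran-2,9'-furo[2,3-h]chromene]-3,4'-dione, via open keto-phenol 13 (not isolated)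
Conditions: Fe(ClO4)3 (10 mol %), 3,3'-bis(2,4,6-triisopropylphenyl)-1,1'-binaphthyl-2,2'-diyl hydrogen phosphate (30 mol %, antipode that leads to the (S)-spiro carbon of 14), CaCO3 (15 mol %), t-BuOOt-Bu (1.5 equiv), ClCH2CH2Cl/(CF3)2CHOH, 25 °C, Ar
Reagents that add atoms: none
Why: Proposed new method: the trivalent iron tris(phosphate) binds 12 as a chelating diketonate and 7 through O7, the peroxide oxidises the assembly, the electrophilic C2 radical of the diketonate (captodatively stabilised by O1 and two carbonyls) is trapped by the nucleophilic C8 of 7, and a second electron transfer with loss of a proton rearomatises ring A to keto-phenol 13. The closest known reaction type is the iron-catalysed cross-dehydrogenative coupling of phenols with α-substituted β-dicarbonyl compounds to 2-hydroxy-2,3-dihydrobenzofurans, whose enantioselective chiral iron phosphate form is known only for 2-naphthols with β-keto esters; new here are a 7-hydroxychromone as the arene and an α-aryloxy 1,3-diketone as the partner. The one ring closed is the dihydrofuran, by reversible 5-exo-trig addition of O7–H to the 4-benzyloxybenzoyl carbonyl of 13 rather than to C3=O, which is deactivated by its 2,4,6-trioxygenated aryl ring. The spiro carbon is set in the C–C bond-forming event, in which the binaphthyl phosphates leave one face of the planar bound diketonate open to the co-bound phenol, and the hemiketal carbon is set under thermodynamic control by ring–chain tautomerism, which places OH syn to C3=O (O–H···O=C hydrogen bond) and the aryl group syn to the small O1. The step needs cross- over homo-coupling, C- over O-attack and C8 over C6: 7 carries the chromone acceptor and should resist oxidation while 12 is easily oxidised to a hindered tertiary radical that should not dimerise, an O-linked mixed ketal would re-ionise in the acidic fluoroalcohol medium, and C8 is the naphthol-like α-position of a 7-hydroxychromone and para to the donor 5-OBn, whereas C6 is shielded by that same benzyl group.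

Step 10
Reactants: 14 hexa-O-benzyl spiro hemiketal
Product: 15 (2S,8'R)-3',4,5',6,8'-pentahydroxy-2',8'-bis(4-hydroxyphenyl)-8'H-spiro[1-benzofuran-2,9'-furo[2,3-h]chromene]-3,4'-dione (target)
Conditions: H2 (1 atm), 10% Pd/C, THF/EtOAc, rt
Reagents that add atoms: none
Why: Catalytic hydrogenolysis of aryl benzyl ethers under neutral conditions frees six phenols, the quaternary spiro carbon has no epimerisation pathway in the absence of acid or base, its fully substituted C–O bonds are shielded from the catalyst surface, and the hemiketal settles again as the hydrogen-bonded (R)-epimer.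

**Compound list**
1 | kaempferol | Oc1cc(O)c2c(=O)c(O)c(-c3ccc(O)cc3)oc2c1 | starting material
2 | kaempferol 3,5,7,4'-tetraacetate | CC(=O)Oc1cc(OC(C)=O)c2c(=O)c(OC(C)=O)c(-c3ccc(OC(C)=O)cc3)oc2c1 | intermediate
3 | 3,5,4'-tri-O-acetylkaempferol | Oc1cc(OC(C)=O)c2c(=O)c(OC(C)=O)c(-c3ccc(OC(C)=O)cc3)oc2c1 | intermediate
4 | 3,5,4'-tri-O-acetyl-7-O-(methoxymethyl)kaempferol | COCOc1cc(OC(C)=O)c2c(=O)c(OC(C)=O)c(-c3ccc(OC(C)=O)cc3)oc2c1 | intermediate
5 | 7-O-(methoxymethyl)kaempferol (not isolated) | COCOc1cc(O)c2c(=O)c(O)c(-c3ccc(O)cc3)oc2c1 | intermediate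
6 | 3,5,4'-tri-O-benzyl-7-O-(methoxymethyl)kaempferol | COCOc1cc(OCc2ccccc2)c2c(=O)c(OCc3ccccc3)c(-c3ccc(OCc4ccccc4)cc3)oc2c1 | intermediate
7 | 3,5,4'-tri-O-benzylkaempferol (free 7-OH) | Oc1cc(OCc2ccccc2)c2c(=O)c(OCc3ccccc3)c(-c3ccc(OCc4ccccc4)cc3)oc2c1 | intermediate
8 | methyl 2,4,6-trihydroxybenzoate | COC(=O)c1c(O)cc(O)cc1O | starting material
9 | methyl 2,4-bis(benzyloxy)-6-hydroxybenzoate | COC(=O)c1c(O)cc(OCc2ccccc2)cc1OCc1ccccc1 | intermediate
10 | 2-bromo-1-[4-(benzyloxy)phenyl]ethan-1-one | O=C(CBr)c1ccc(OCc2ccccc2)cc1 | starting material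
11 | methyl 2,4-bis(benzyloxy)-6-{2-[4-(benzyloxy)phenyl]-2-oxoethoxy}benzoate | COC(=O)c1c(OCC(=O)c2ccc(OCc3ccccc3)cc2)cc(OCc2ccccc2)cc1OCc1ccccc1 | intermediate
12 | [4,6-bis(benzyloxy)-3-hydroxy-1-benzofuran-2-yl][4-(benzyloxy)phenyl]methanone (enol tautomer) | O=C(c1ccc(OCc2ccccc2)cc1)c1oc2cc(OCc3ccccc3)cc(OCc3ccccc3)c2c1O | intermediate
13 | (R)-4,6-bis(benzyloxy)-2-[4-(benzyloxy)benzoyl]-2-{3,5-bis(benzyloxy)-2-[4-(benzyloxy)phenyl]-7-hydroxy-4-oxo-4H-chromen-8-yl}-1-benzofuran-3(2H)-one (open keto-phenol, not isolated) | O=C1c2c(OCc3ccccc3)cc(OCc3ccccc3)cc2O[C@]1(c1c(O)cc(OCc5ccccc5)c3c(=O)c(OCc5ccccc5)c(-c4ccc(OCc5ccccc5)cc4)oc13)C(=O)c1ccc(OCc3ccccc3)cc1 | intermediate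
14 | (2S,8'R)-hexa-O-benzyl spiro hemiketal (all six phenols of 15 as benzyl ethers, hemiketal OH free, OH syn to C3=O) | O=C1c2c(OCc3ccccc3)cc(OCc3ccccc3)cc2O[C@@]12c1c(cc(OCc5ccccc5)c3c(=O)c(OCc5ccccc5)c(-c4ccc(OCc5ccccc5)cc4)oc13)O[C@]2(O)c1ccc(OCc3ccccc3)cc1 | intermediate
15 | (2S,8'R)-3',4,5',6,8'-pentahydroxy-2',8'-bis(4-hydroxyphenyl)-8'H-spiro[1-benzofuran-2,9'-furo[2,3-h]chromene]-3,4'-dione | O=C1c2c(O)cc(O)cc2O[C@@]12c1c(cc(O)c3c(=O)c(O)c(-c4ccc(O)cc4)oc13)O[C@]2(O)c1ccc(O)cc1 | target

Total step count: 10. Longest linear sequence: 7 (steps 1–5, 9, 10).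

**Steps most likely to fail**

1. Step 9 (new method).
   - What may go wrong: the C2 radical of the bound diketonate may be intercepted at oxygen or by peroxide fragments instead of by C8. Attack may also leak to C6, or the two faces of the diketonate may be poorly told apart.
   - Fallback: known chemistry throughout. It uses ligand coupling at tetravalent lead in place of oxidative coupling, fixes the regiochemistry with a halogen, and parts the enantiomers by resolution. It sets out from 6 and 12 and comes back at 14.
   - Electrophilic iodination of 6 (N-iodosuccinimide, MeCN), which goes to C8 in 5,7-dialkoxyflavones, should give the 8-iodide F1.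
   - Stannylation (Bu3SnSnBu3, Pd(PPh3)4, toluene, 100 °C) should give the 8-tributylstannane F2.
   - Tin–lead exchange (Pb(OAc)4, Hg(OAc)2 cat., CHCl3) should give the aryllead triacetate F3.
   - Pinhey arylation of 12 with it (pyridine, CHCl3, 40–60 °C) should give the racemic 7-O-MOM diketone F4.
   - Aqueous HCl in THF then removes the MOM group. The freed keto-phenol, 13 together with the enantiomer of 13 F5, closes to the racemic hemiketal.
   - From that racemate 14 is parted from the enantiomer of 14 F6 by preparative chromatography on cellulose tris(3,5-dimethylphenylcarbamate).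

2. Step 10.
   - What may go wrong: reductive cleavage of the benzylic C–O bonds at the spiro and hemiketal carbons, or saturation of the chromone C2=C3 bond, may compete with the slow removal of the more hindered benzyl groups. The emerging polyphenol may also poison the catalyst.
   - Fallback: non-reductive Lewis acid debenzylation with BCl3 and pentamethylbenzene as benzyl cation trap (CH2Cl2, −78 °C), followed by aqueous work-up that lets the hemiketal re-form under thermodynamic control. It sets out from 14 and comes back at 15, with no new compound F0.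

3. Step 5.
   - What may go wrong: the 5-O-benzyl group, activated by the peri C4 carbonyl, may be lost in the acidic medium before the MOM acetal is fully cleaved.
   - Fallback: the temporary group is changed to an allyl ether, which is taken off under neutral catalysis by zerovalent palladium. It sets out from 3 and comes back at 7.
   - Mitsunobu etherification of 3 (allyl alcohol, PPh3, diisopropyl azodicarboxylate, THF) should give 7-O-allyl-3,5,4'-tri-O-acetylkaempferol F7.
   - K2CO3 in MeOH/THF should give 7-O-allylkaempferol F8, which is not isolated.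
   - BnBr, K2CO3, DMF, 70 °C should give 7-O-allyl-3,5,4'-tri-O-benzylkaempferol F9.
   - Pd(PPh3)4 with morpholine in THF at rt then transfers the allyl group to the amine and should give 7.

**Further compounds**
F1 | step 9 | 3,5,4'-tri-O-benzyl-8-iodo-7-O-(methoxymethyl)kaempferol | COCOc1cc(OCc2ccccc2)c2c(=O)c(OCc3ccccc3)c(-c3ccc(OCc4ccccc4)cc3)oc2c1I
F2 | step 9 | 3,5,4'-tri-O-benzyl-7-O-(methoxymethyl)-8-(tributylstannyl)kaempferol | COCOc1cc(OCc2ccccc2)c2c(=O)c(OCc3ccccc3)c(-c3ccc(OCc4ccccc4)cc3)oc2c1[Sn](CCCC)(CCCC)CCCC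
F3 | step 9 | [3,5,4'-tri-O-benzyl-7-O-(methoxymethyl)kaempferol-8-yl]lead triacetate | COCOc1cc(OCc2ccccc2)c2c(=O)c(OCc3ccccc3)c(-c3ccc(OCc4ccccc4)cc3)oc2c1[Pb](OC(C)=O)(OC(C)=O)OC(C)=O
F4 | step 9 | racemic 4,6-bis(benzyloxy)-2-[4-(benzyloxy)benzoyl]-2-{3,5-bis(benzyloxy)-2-[4-(benzyloxy)phenyl]-7-(methoxymethoxy)-4-oxo-4H-chromen-8-yl}-1-benzofuran-3(2H)-one (racemate, no configuration drawn) | O=C1c2c(OCc3ccccc3)cc(OCc3ccccc3)cc2OC1(c1c(OCOC)cc(OCc5ccccc5)c3c(=O)c(OCc5ccccc5)c(-c4ccc(OCc5ccccc5)cc4)oc13)C(=O)c1ccc(OCc3ccccc3)cc1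
F5 | step 9 | (S)-enantiomer of 13 | O=C1c2c(OCc3ccccc3)cc(OCc3ccccc3)cc2O[C@@]1(c1c(O)cc(OCc5ccccc5)c3c(=O)c(OCc5ccccc5)c(-c4ccc(OCc5ccccc5)cc4)oc13)C(=O)c1ccc(OCc3ccccc3)cc1
F6 | step 9 | (2R,8'S)-enantiomer of 14 | O=C1c2c(OCc3ccccc3)cc(OCc3ccccc3)cc2O[C@]12c1c(cc(OCc5ccccc5)c3c(=O)c(OCc5ccccc5)c(-c4ccc(OCc5ccccc5)cc4)oc13)O[C@@]2(O)c1ccc(OCc3ccccc3)cc1
F0 | step 10 | none | none
F7 | step 5 | 7-O-allyl-3,5,4'-tri-O-acetylkaempferol | C=CCOc1cc(OC(C)=O)c2c(=O)c(OC(C)=O)c(-c3ccc(OC(C)=O)cc3)oc2c1
F8 | step 5 | 7-O-allylkaempferol | C=CCOc1cc(O)c2c(=O)c(O)c(-c3ccc(O)cc3)oc2c1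
F9 | step 5 | 7-O-allyl-3,5,4'-tri-O-benzylkaempferol | C=CCOc1cc(OCc2ccccc2)c2c(=O)c(OCc3ccccc3)c(-c3ccc(OCc4ccccc4)cc3)oc2c1
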